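**Retrosynthetic overview**
- Final step: global O-demethylation of the tetramethyl ether 9 of the target.
- Key disconnection: the ArCH2–Ar' bond, made by Friedel–Crafts benzylation of C2-symmetric 1,4-dibromo-2,3-dimethoxybenzene (7) with the fully substituted benzyl bromide 4. The only free position of 7 gives the ring A pattern directly.
- Ring B electrophile 4: 4-methylcatechol → exhaustive ring bromination → O-methylation → benzylic bromination.
- Ring A nucleophile 7: 3,6-dilithiation of veratrole, then bromination.
- No ring is constructed; both benzene rings come from commercial aromatics.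

Assumption: the target has no stereocentre, so "single enantiomer" is taken to mean the one achiral compound and no stereocontrol is needed.

**Step 1**
Reactants: 1 4-methylbenzene-1,2-diol (4-methylcatechol)
Product: 2 3,4,6-tribromo-5-methylbenzene-1,2-diol
Conditions: Br2 (3.3 equiv), AcOH/CHCl3, 0 °C → rt; aq NaHSO3 work-up
Reagents that add atoms: bromine, BrBr
Why: Exhaustive electrophilic aromatic bromination, since all three free ring positions are ortho or para to a catechol OH and no other site exists.

**Step 2**
Reactants: 2 3,4,6-tribromo-5-methylbenzene-1,2-diol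
Product: 3 1,2,4-tribromo-5,6-dimethoxy-3-methylbenzene
Conditions: MeI (excess), K2CO3, DMF, N2, rt → 50 °C
Reagents that add atoms: iodomethane, CI
Why: Williamson O-methylation of the acidic bromophenols, which protects the catechol against oxidation and against the radical and Lewis-acid steps that follow.

**Step 3**
Reactants: 3 1,2,4-tribromo-5,6-dimethoxy-3-methylbenzene
Product: 4 1,2,4-tribromo-3-(bromomethyl)-5,6-dimethoxybenzene
Conditions: NBS (1.1 equiv), cat. AIBN, PhCF3, reflux
Reagents that add atoms: N-bromosuccinimide, O=C1CCC(=O)N1Br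
Why: Wohl–Ziegler radical bromination at the only benzylic C–H position, with the fully substituted ring excluding nuclear bromination.

**Step 4**
Reactants: 5 1,2-dimethoxybenzene (veratrole)
Product: 7 1,4-dibromo-2,3-dimethoxybenzene, via 3,6-dilithio-1,2-dimethoxybenzene 6 (not isolated)
Conditions: n-BuLi (3 equiv), TMEDA, hexane/Et2O, rt → reflux; then BrCCl2CCl2Br, THF, −78 °C → rt
Reagents that add atoms: 1,2-dibromo-1,1,2,2-tetrachloroethane, BrC(Cl)(Cl)C(Cl)(Cl)Br
Why: Double directed ortho-metalation, each OMe directing lithiation to its own ortho position, followed by electrophilic bromination of both C–Li bonds.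

**Step 5**
Reactants: 4 1,2,4-tribromo-3-(bromomethyl)-5,6-dimethoxybenzene; 7 1,4-dibromo-2,3-dimethoxybenzene (3 equiv, excess recovered)
Product: 9 1,2,4-tribromo-3-[(2,5-dibromo-3,4-dimethoxyphenyl)methyl]-5,6-dimethoxybenzene, via 2,3,6-tribromo-4,5-dimethoxybenzyl triflate 8 (not isolated)
Conditions: AgOTf (1.2 equiv), CH2Cl2, dark, 0 °C → rt
Reagents that add atoms: none
Why: Silver-promoted Friedel–Crafts benzylation, in which the benzyl triflate/cation (para-OMe stabilised) attacks one of the two equivalent free positions of 7, each para to an OMe, so a single regioisomer results and the blocked electrophile cannot self-condense.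

**Step 6**
Reactants: 9 1,2,4-tribromo-3-[(2,5-dibromo-3,4-dimethoxyphenyl)methyl]-5,6-dimethoxybenzene
Product: 11 3,6-dibromo-4-[(2,3,6-tribromo-4,5-dihydroxyphenyl)methyl]benzene-1,2-diol (target), via bis(2-bromo-1,3,2-benzodioxaborole) ester 10 (not isolated)
Conditions: BBr3 (6–8 equiv), CH2Cl2, −78 °C → rt; then ice-water/MeOH
Reagents that add atoms: none
Why: Lewis-acid cleavage of all four aryl methyl ethers with BBr3 (loss of MeBr) and hydrolysis of the cyclic borate esters on work-up, leaving aryl bromides and the diarylmethane untouched.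

**Compound list**
1 | 4-methylbenzene-1,2-diol | Cc1ccc(O)c(O)c1 | starting material
2 | 3,4,6-tribromo-5-methylbenzene-1,2-diol | Cc1c(Br)c(O)c(O)c(Br)c1Br | intermediate
3 | 1,2,4-tribromo-5,6-dimethoxy-3-methylbenzene | Cc1c(Br)c(OC)c(OC)c(Br)c1Br | intermediate
4 | 1,2,4-tribromo-3-(bromomethyl)-5,6-dimethoxybenzene | BrCc1c(Br)c(OC)c(OC)c(Br)c1Br | intermediate
5 | 1,2-dimethoxybenzene (veratrole) | COc1ccccc1OC | starting material
6 | 3,6-dilithio-1,2-dimethoxybenzene (not isolated) | COc1c([Li])ccc([Li])c1OC | intermediate
7 | 1,4-dibromo-2,3-dimethoxybenzene | COc1c(Br)ccc(Br)c1OC | intermediate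
8 | 2,3,6-tribromo-4,5-dimethoxybenzyl trifluoromethanesulfonate (not isolated) | FC(F)(F)S(=O)(=O)OCc1c(Br)c(OC)c(OC)c(Br)c1Br | intermediate
9 | 1,2,4-tribromo-3-[(2,5-dibromo-3,4-dimethoxyphenyl)methyl]-5,6-dimethoxybenzene | COc1c(Br)cc(Cc2c(Br)c(OC)c(OC)c(Br)c2Br)c(Br)c1OC | intermediate
10 | bis(2-bromo-1,3,2-benzodioxaborole) ester of the target (not isolated) | BrB1Oc2c(Br)cc(Cc3c(Br)c4OB(Br)Oc4c(Br)c3Br)c(Br)c2O1 | intermediate
11 | 3,6-dibromo-4-[(2,3,6-tribromo-4,5-dihydroxyphenyl)methyl]benzene-1,2-diol | Oc1c(Br)cc(Cc2c(Br)c(O)c(O)c(Br)c2Br)c(Br)c1O | target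

**Step count**
Total steps: 6. Longest linear sequence: 5 (steps 1, 2, 3, 5, 6).

**Steps most likely to fail, with fallbacks**

Step 5 (Friedel–Crafts benzylation of a doubly brominated, hindered arene with a hindered benzyl electrophile). The fallback replaces the cationic C–C bond formation by a carbonyl addition followed by deoxygenation. It sets out from 4 and 7 and comes back at 9. Bromide 4 is oxidised with N-methylmorpholine N-oxide in MeCN (Kornblum-type) to 2,3,6-tribromo-4,5-dimethoxybenzaldehyde F1. Separately, 7 is magnesiated at its only C–H type (ortho to Br) with TMPMgCl·LiCl in THF at 0 °C to give (2,5-dibromo-3,4-dimethoxyphenyl)magnesium chloride F2. Adding F2 to F1 gives racemic (2,5-dibromo-3,4-dimethoxyphenyl)(2,3,6-tribromo-4,5-dimethoxyphenyl)methanol F3. Ionic hydrogenation of F3 with Et3SiH/TFA in CH2Cl2 removes the carbinol oxygen and its transient stereocentre and delivers 9.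

Step 4 (incomplete dilithiation would give mono/di-bromide mixtures). The fallback uses silicon placeholders and ipso-substitution instead of direct bromination of a dianion. It sets out from 5 and comes back at 7. One ortho-lithiation (n-BuLi/TMEDA) with TMSCl quench gives 1,2-dimethoxy-3-(trimethylsilyl)benzene F4. A second ortho-lithiation/TMSCl cycle, directed by the other OMe, gives 1,2-dimethoxy-3,6-bis(trimethylsilyl)benzene F5, which is easily purified. Ipso-bromodesilylation of F5 with Br2 in CH2Cl2 at 0 °C gives 7.

Step 1 (excess bromine may oxidise the free catechol to an o-quinone). The fallback inverts the order so that bromination is done on the oxidation-resistant ether. It sets out from 1 and comes back at 3. Compound 1 is O-methylated (MeI, K2CO3, DMF) to 1,2-dimethoxy-4-methylbenzene F6. F6 is then exhaustively ring-brominated (excess Br2, cat. Fe powder, CHCl3, reflux) to give 3 directly, bypassing 2.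

**Further compounds**
F1 | step 5 | 2,3,6-tribromo-4,5-dimethoxybenzaldehyde | O=Cc1c(Br)c(OC)c(OC)c(Br)c1Br
F2 | step 5 | (2,5-dibromo-3,4-dimethoxyphenyl)magnesium chloride | COc1c(Br)cc([Mg]Cl)c(Br)c1OC
F3 | step 5 | (2,5-dibromo-3,4-dimethoxyphenyl)(2,3,6-tribromo-4,5-dimethoxyphenyl)methanol (racemic) | COc1c(Br)cc(C(O)c2c(Br)c(OC)c(OC)c(Br)c2Br)c(Br)c1OC
F4 | step 4 | 1,2-dimethoxy-3-(trimethylsilyl)benzene | COc1cccc([Si](C)(C)C)c1OC
F5 | step 4 | 1,2-dimethoxy-3,6-bis(trimethylsilyl)benzene | COc1c([Si](C)(C)C)ccc([Si](C)(C)C)c1OC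
F6 | step 1 | 1,2-dimethoxy-4-methylbenzene | Cc1ccc(OC)c(OC)c1
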